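The route opens the furan at its C2=C3 double bond. C2 carries O1 and the 2,4-dioxygenated ring B; C3 is bonded to C3a of the benzo ring A and carries the carbon that becomes the formyl group. Both are traced back to carbonyl carbons: an aryl ester and an ortho acetyl group on ring A. One titanium-mediated reductive coupling joins them, closes the five-membered ring and delivers the aromatic 3-methylbenzofuran with the whole carbon skeleton in place. The precursor is a pentasubstituted ring A acetophenone whose less hindered ortho oxygen, the future O1, is acylated with 2,4-bis(benzyloxy)benzoic acid; the other phenol is benzylated and the side chain is already hydrated.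

Key step: step 6

Assumption: the tertiary alcohol is carried unprotected through the titanium step, where it should only bind extra reagent as a titanium alkoxide; benzyl bromide, benzyl alcohol and all other reagents are purchased.

Design notes: an aryl ester ortho to an acetyl group is prone to base-induced acyl transfer (Baker–Venkataraman rearrangement), so after its installation it is never exposed to carbonate or alkoxide bases. The alkene is hydrated only after both phenols are capped, so no free phenol sits next to the alkene or the new tertiary alcohol.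

Step 1
Reactants: 1 2,6-dihydroxy-4-methoxyacetophenone; 2 1-bromo-3-methylbut-2-ene
Product: 3 1-[2,6-dihydroxy-4-methoxy-3-(3-methylbut-2-en-1-yl)phenyl]ethan-1-one
Conditions: 10% aq KOH, 0 °C to rt, 2 (1 equiv) added slowly
Reagents that add atoms: none
Why: C-alkylation of an ambident phenoxide by an allylic bromide in water, where hydrogen bonding shields the oxygen atoms, and because the two free ring positions of 1 are equivalent by symmetry only one mono-C-prenyl isomer can form, the O-prenyl and bis-prenyl side products being removed by chromatography.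

Step 2
Reactants: 4 2,4-dihydroxybenzoic acid
Product: 6 2,4-bis(benzyloxy)benzoic acid, via tribenzylated ester 5 (not isolated)
Conditions: BnBr, K2CO3, DMF, 70 °C; then aq NaOH, MeOH, 70 °C; aq HCl work-up
Reagents that add atoms: benzyl bromide, BrCc1ccccc1; sodium hydroxide, [Na+].[OH-]
Why: Williamson etherification of both phenols together with alkylation of the carboxylate, followed by saponification of the benzyl ester, which leaves the two aryl benzyl ethers untouched.

Step 3
Reactants: 6 2,4-bis(benzyloxy)benzoic acid; 3 1-[2,6-dihydroxy-4-methoxy-3-(3-methylbut-2-en-1-yl)phenyl]ethan-1-one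
Product: 8 2-acetyl-3-hydroxy-5-methoxy-4-(3-methylbut-2-en-1-yl)phenyl 2,4-bis(benzyloxy)benzoate, via aroyl chloride 7 (not isolated)
Conditions: 6, (COCl)2, DMF (cat.), CH2Cl2, 0 °C to rt, concentrate; then 3, Et3N, DMAP (cat.), CH2Cl2, 0 °C, 1.0 equiv of 7 added slowly
Reagents that add atoms: none
Why: acid chloride formation followed by O-acylation of a phenol, in which the phenol flanked by the acetyl group and a ring hydrogen is far more accessible to the ortho-substituted aroyl chloride than the phenol wedged between the acetyl and prenyl groups, so one equivalent at 0 °C should stop at this mono-ester.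

Step 4
Reactants: 8 2-acetyl-3-hydroxy-5-methoxy-4-(3-methylbut-2-en-1-yl)phenyl 2,4-bis(benzyloxy)benzoate
Product: 9 2-acetyl-3-(benzyloxy)-5-methoxy-4-(3-methylbut-2-en-1-yl)phenyl 2,4-bis(benzyloxy)benzoate
Conditions: BnOH, PPh3, DIAD, THF, 0 °C to rt
Reagents that add atoms: benzyl alcohol, OCc1ccccc1
Why: Mitsunobu etherification alkylates the remaining acidic, chelated phenol with a primary alcohol under essentially neutral conditions, so no enolate or free phenoxide is generated that could trigger Baker–Venkataraman acyl transfer or transesterification of the neighbouring aryl ester.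

Step 5
Reactants: 9 2-acetyl-3-(benzyloxy)-5-methoxy-4-(3-methylbut-2-en-1-yl)phenyl 2,4-bis(benzyloxy)benzoate
Product: 10 2-acetyl-3-(benzyloxy)-4-(3-hydroxy-3-methylbutyl)-5-methoxyphenyl 2,4-bis(benzyloxy)benzoate
Conditions: Co(acac)2 (cat.), PhSiH3, O2 (1 atm), THF, rt
Reagents that add atoms: dioxygen, O=O
Why: Mukaiyama hydration, in which a cobalt hydride formed from Co(acac)2 and PhSiH3 transfers a hydrogen atom to the trisubstituted alkene and the tertiary radical is trapped by O2 and reduced to the Markovnikov tertiary alcohol, while the ketone, the ester and the benzyl ethers are inert to these conditions.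

Step 6
Reactants: 10 2-acetyl-3-(benzyloxy)-4-(3-hydroxy-3-methylbutyl)-5-methoxyphenyl 2,4-bis(benzyloxy)benzoate
Product: 11 4-{4-(benzyloxy)-2-[2,4-bis(benzyloxy)phenyl]-6-methoxy-3-methyl-1-benzofuran-5-yl}-2-methylbutan-2-ol
Conditions: TiCl3, Zn dust (both in excess), THF, reflux; 10 in THF added over several hours by syringe pump (high dilution)
Reagents that add atoms: none
Why: Zinc reduces TiCl3 to low-valent titanium, which transfers an electron to the aryl ketone to give a titanium-bound ketyl; the ketyl carbon adds to the titanium-activated carbonyl of the neighbouring aryl ester, forming the C2–C3 bond, and the oxophilic metal then strips both oxygen atoms from the resulting titanium diolate to leave the C2=C3 double bond of an aromatic furan. The closest known reaction type is the intramolecular McMurry-type keto–ester coupling that converts ortho-acyloxy aryl ketones into benzofurans and ortho-acylamino aryl ketones into indoles. The five-membered ring closes by carbon–carbon bond formation between two carbonyl carbons, formally a 5-exo-trig attack of the ketyl carbon on the ester C=O, with O1 already in place as the ester oxygen. No stereocentre is created. The step needs intramolecular keto–ester coupling to outrun intermolecular pinacol coupling and plain reduction of the ketone, and this is secured by the ortho relationship of the two carbonyl groups, by slow addition of 10 into excess reagent at high dilution and by the gain of aromaticity. Esters alone are reduced only slowly, aryl benzyl ethers are inert, and the tertiary alcohol should merely bind titanium as an alkoxide, for which extra reagent is allowed.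

Step 7
Reactants: 11 4-{4-(benzyloxy)-2-[2,4-bis(benzyloxy)phenyl]-6-methoxy-3-methyl-1-benzofuran-5-yl}-2-methylbutan-2-ol
Product: 12 4-(benzyloxy)-2-[2,4-bis(benzyloxy)phenyl]-5-(3-hydroxy-3-methylbutyl)-6-methoxy-1-benzofuran-3-carbaldehyde
Conditions: SeO2, 1,4-dioxane, reflux
Reagents that add atoms: selenium dioxide, O=[Se]=O
Why: Riley oxidation, in which SeO2 attacks the methyl group on the electron-rich furan double bond by an ene reaction and [2,3]-sigmatropic shift and carries the resulting alcohol on to the aldehyde, which as a vinylogous formate resists further oxidation, while the benzyl ethers and the tertiary alcohol offer no comparably activated C–H bond.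

Step 8
Reactants: 12 4-(benzyloxy)-2-[2,4-bis(benzyloxy)phenyl]-5-(3-hydroxy-3-methylbutyl)-6-methoxy-1-benzofuran-3-carbaldehyde
Product: 13 2-(2,4-dihydroxyphenyl)-4-hydroxy-5-(3-hydroxy-3-methylbutyl)-6-methoxy-1-benzofuran-3-carbaldehyde
Conditions: H2 (1 atm), 10% Pd/C, EtOAc, rt, stopped once debenzylation is complete
Reagents that add atoms: none
Why: hydrogenolysis of the three aryl benzyl ethers over Pd/C is fast at atmospheric pressure in ethyl acetate, whereas the aldehyde, deactivated as a vinylogous formate conjugated to O1, and the tetrasubstituted furan double bond are reduced much more slowly, so the reaction is halted after three equivalents of H2.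

Compound list
1 | 2,6-dihydroxy-4-methoxyacetophenone, 1-(2,6-dihydroxy-4-methoxyphenyl)ethan-1-one | CC(=O)c1c(O)cc(OC)cc1O | starting material
2 | 1-bromo-3-methylbut-2-ene (prenyl bromide) | CC(C)=CCBr | starting material
3 | 1-[2,6-dihydroxy-4-methoxy-3-(3-methylbut-2-en-1-yl)phenyl]ethan-1-one | CC(=O)c1c(O)cc(OC)c(CC=C(C)C)c1O | intermediate
4 | 2,4-dihydroxybenzoic acid | O=C(O)c1ccc(O)cc1O | starting material
5 | benzyl 2,4-bis(benzyloxy)benzoate (not isolated) | O=C(OCc1ccccc1)c1ccc(OCc2ccccc2)cc1OCc1ccccc1 | intermediate
6 | 2,4-bis(benzyloxy)benzoic acid | O=C(O)c1ccc(OCc2ccccc2)cc1OCc1ccccc1 | intermediate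
7 | 2,4-bis(benzyloxy)benzoyl chloride (not isolated) | O=C(Cl)c1ccc(OCc2ccccc2)cc1OCc1ccccc1 | intermediate
8 | 2-acetyl-3-hydroxy-5-methoxy-4-(3-methylbut-2-en-1-yl)phenyl 2,4-bis(benzyloxy)benzoate | CC(=O)c1c(OC(=O)c2ccc(OCc3ccccc3)cc2OCc2ccccc2)cc(OC)c(CC=C(C)C)c1O | intermediate
9 | 2-acetyl-3-(benzyloxy)-5-methoxy-4-(3-methylbut-2-en-1-yl)phenyl 2,4-bis(benzyloxy)benzoate | CC(=O)c1c(OC(=O)c2ccc(OCc3ccccc3)cc2OCc2ccccc2)cc(OC)c(CC=C(C)C)c1OCc1ccccc1 | intermediate
10 | 2-acetyl-3-(benzyloxy)-4-(3-hydroxy-3-methylbutyl)-5-methoxyphenyl 2,4-bis(benzyloxy)benzoate | CC(=O)c1c(OC(=O)c2ccc(OCc3ccccc3)cc2OCc2ccccc2)cc(OC)c(CCC(C)(C)O)c1OCc1ccccc1 | intermediate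
11 | 4-{4-(benzyloxy)-2-[2,4-bis(benzyloxy)phenyl]-6-methoxy-3-methyl-1-benzofuran-5-yl}-2-methylbutan-2-ol | Cc1c(-c2ccc(OCc3ccccc3)cc2OCc2ccccc2)oc2cc(OC)c(CCC(C)(C)O)c(OCc3ccccc3)c12 | intermediate
12 | 4-(benzyloxy)-2-[2,4-bis(benzyloxy)phenyl]-5-(3-hydroxy-3-methylbutyl)-6-methoxy-1-benzofuran-3-carbaldehyde | O=Cc1c(-c2ccc(OCc3ccccc3)cc2OCc2ccccc2)oc2cc(OC)c(CCC(C)(C)O)c(OCc3ccccc3)c12 | intermediate
13 | 2-(2,4-dihydroxyphenyl)-4-hydroxy-5-(3-hydroxy-3-methylbutyl)-6-methoxy-1-benzofuran-3-carbaldehyde | COc1cc2oc(-c3ccc(O)cc3O)c(C=O)c2c(O)c1CCC(C)(C)O | target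

Total step count: 8. Longest linear sequence: 7 steps (from 1 through steps 1, 3, 4, 5, 6, 7, 8; the branch from 4 through steps 2, 3, 4, 5, 6, 7, 8 is equally long).

Steps most likely to fail

Step 6 is the riskiest. The ketyl may couple between molecules (pinacol formation) or simply be reduced, the aryl ester may be cleaved reductively, or the tertiary alcohol may ionise under the Lewis-acidic titanium and zinc chlorides. The fallback sets out from 10 and comes back at 11, forming the same C2=C3 bond by polar chemistry. LiAlH4 in THF at 0 °C should reduce the ketone and cleave the aryl ester to give racemic 3-(benzyloxy)-2-(1-hydroxyethyl)-4-(3-hydroxy-3-methylbutyl)-5-methoxyphenol F1. PPh3·HBr in MeCN at room temperature should convert this very electron-rich ortho-hydroxy benzylic alcohol into racemic {1-[2-(benzyloxy)-6-hydroxy-3-(3-hydroxy-3-methylbutyl)-4-methoxyphenyl]ethyl}triphenylphosphonium bromide F2. Acylation of its phenol with 7 (made from 6 as in step 3) and Et3N in toluene should give the O-aroyl phosphonium bromide F3, which is not isolated. On heating with further Et3N, the ylide of F3 should attack the ester carbonyl in an intramolecular Wittig reaction and give 11.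

Step 8 is next. Hydrogenation may run past debenzylation, reducing the aldehyde to the alcohol or the methyl group, or saturating the furan double bond. The fallback sets out from 11 and comes back at 13, removing the benzyl groups before the aldehyde exists. Hydrogenolysis of 11 (H2, Pd/C, EtOAc) should give 2-(2,4-dihydroxyphenyl)-5-(3-hydroxy-3-methylbutyl)-6-methoxy-3-methyl-1-benzofuran-4-ol F4. Ac2O in pyridine at room temperature should cap the three phenols as 4-[4-(acetyloxy)-5-(3-hydroxy-3-methylbutyl)-6-methoxy-3-methyl-1-benzofuran-2-yl]-1,3-phenylene diacetate F5. Riley oxidation (SeO2, dioxane, reflux) should then give 4-[4-(acetyloxy)-3-formyl-5-(3-hydroxy-3-methylbutyl)-6-methoxy-1-benzofuran-2-yl]-1,3-phenylene diacetate F6. Methanolysis of the aryl acetates (K2CO3, degassed MeOH, 0 °C) should release 13 without any reducing agent.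

Step 4 is third. Alkylation of the hindered, hydrogen-bonded phenol may stall, or the neighbouring aryl ester may be transferred or lost. The same fallback also answers insufficient site selectivity in the acylation of step 3. It sets out from 3 and comes back at 9, introducing the base-sensitive ester last. TIPSCl and imidazole in DMF should silylate the less hindered phenol to give 1-{2-hydroxy-4-methoxy-3-(3-methylbut-2-en-1-yl)-6-[(triisopropylsilyl)oxy]phenyl}ethan-1-one F7. BnBr and K2CO3 in DMF should benzylate the remaining phenol to give 1-{2-(benzyloxy)-4-methoxy-3-(3-methylbut-2-en-1-yl)-6-[(triisopropylsilyl)oxy]phenyl}ethan-1-one F8. TBAF in THF at 0 °C should remove the silyl group to give 1-[2-(benzyloxy)-6-hydroxy-4-methoxy-3-(3-methylbut-2-en-1-yl)phenyl]ethan-1-one F9. Acylation of F9 with 7 (Et3N, DMAP, CH2Cl2, 0 °C) should give 9.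

Further compounds
F1 | step 6 | racemic 3-(benzyloxy)-2-(1-hydroxyethyl)-4-(3-hydroxy-3-methylbutyl)-5-methoxyphenol | CC(O)c1c(O)cc(OC)c(CCC(C)(C)O)c1OCc1ccccc1
F2 | step 6 | racemic {1-[2-(benzyloxy)-6-hydroxy-3-(3-hydroxy-3-methylbutyl)-4-methoxyphenyl]ethyl}triphenylphosphonium bromide | CC(c1c(O)cc(OC)c(CCC(C)(C)O)c1OCc1ccccc1)[P+](c1ccccc1)(c1ccccc1)c1ccccc1.[Br-]
F3 | step 6 | racemic O-aroyl phosphonium bromide, the 2,4-bis(benzyloxy)benzoate of the phenol of F2 (not isolated) | CC(c1c(OC(=O)c2ccc(OCc3ccccc3)cc2OCc2ccccc2)cc(OC)c(CCC(C)(C)O)c1OCc1ccccc1)[P+](c1ccccc1)(c1ccccc1)c1ccccc1.[Br-]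
F4 | step 8 | 2-(2,4-dihydroxyphenyl)-5-(3-hydroxy-3-methylbutyl)-6-methoxy-3-methyl-1-benzofuran-4-ol | Cc1c(-c2ccc(O)cc2O)oc2cc(OC)c(CCC(C)(C)O)c(O)c12
F5 | step 8 | 4-[4-(acetyloxy)-5-(3-hydroxy-3-methylbutyl)-6-methoxy-3-methyl-1-benzofuran-2-yl]-1,3-phenylene diacetate | Cc1c(-c2ccc(OC(C)=O)cc2OC(C)=O)oc2cc(OC)c(CCC(C)(C)O)c(OC(C)=O)c12
F6 | step 8 | 4-[4-(acetyloxy)-3-formyl-5-(3-hydroxy-3-methylbutyl)-6-methoxy-1-benzofuran-2-yl]-1,3-phenylene diacetate | O=Cc1c(-c2ccc(OC(C)=O)cc2OC(C)=O)oc2cc(OC)c(CCC(C)(C)O)c(OC(C)=O)c12
F7 | step 4 | 1-{2-hydroxy-4-methoxy-3-(3-methylbut-2-en-1-yl)-6-[(triisopropylsilyl)oxy]phenyl}ethan-1-one | CC(=O)c1c(O[Si](C(C)C)(C(C)C)C(C)C)cc(OC)c(CC=C(C)C)c1O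
F8 | step 4 | 1-{2-(benzyloxy)-4-methoxy-3-(3-methylbut-2-en-1-yl)-6-[(triisopropylsilyl)oxy]phenyl}ethan-1-one | CC(=O)c1c(O[Si](C(C)C)(C(C)C)C(C)C)cc(OC)c(CC=C(C)C)c1OCc1ccccc1
F9 | step 4 | 1-[2-(benzyloxy)-6-hydroxy-4-methoxy-3-(3-methylbut-2-en-1-yl)phenyl]ethan-1-one | CC(=O)c1c(O)cc(OC)c(CC=C(C)C)c1OCc1ccccc1
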